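Ring A is read as a folded tri-β-carbonyl chain: oxygen sits on C5, C7 and C8a, while C4a, C6 and C8 are enolate carbons. Everything rests on disconnecting C4a–C5. In one operation a magnesium-templated Claisen (Dieckmann) closure forms that bond, closes ring A and aromatises it to the 5,7-diol. Because the C8a–O1 enol ether is already locked in ring C, only the 6-prenyl isomer can form and ring C never has to be closed through a phenol. The precursor is a (2S)-2-aryl-2,3-dihydropyran-4-one whose position 6 (the future C8a) carries the chain CH2–CO–CH(prenyl)–CO2Me (future C8, C7, C6, C5), with the ring B phenol masked as its MOM ether.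

Key step: step 8

Atom labels C2 to C8a are those of the flavanone and are used for the same carbons in the precursor.

Assumption: the sense of induction in step 3 is taken from benzaldehyde under BINOL–titanium catalysis, where the (S)-ligand directs carbon nucleophiles to the Si face. With the priorities O > aryl > CH2 > H this gives (S); the (R)-ligand would be used if the sense proved opposite.

Remark: the keto ester chain is attached in two operations (steps 4 and 7). The first uses an electrophile without acidic hydrogens and the second a nearly neutral C-acylation, so the precursor first meets a basic medium in the key step. The methyl ester matches the methoxide base.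

Step 1
Reactants: 1 vanillin
Product: 2 3-methoxy-4-(methoxymethoxy)benzaldehyde
Conditions: MOMCl, i-Pr2NEt, CH2Cl2, 0 °C → rt
Reagents that add atoms: chloromethyl methyl ether, COCCl
Why: O-Alkylation of the phenol with the α-chloro ether (Williamson-type ether synthesis) gives an acetal that is inert to the amide, magnesium and alkoxide bases used later and keeps the 4'-oxygen from becoming a phenoxide.

Step 2
Reactants: 3 acetylacetone
Product: 4 (3Z)-2,4-bis(trimethylsilyloxy)penta-1,3-diene
Conditions: TMSOTf (2.2 equiv), Et3N (2.5 equiv), Et2O, 0 °C → rt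
Reagents that add atoms: trimethylsilyl trifluoromethanesulfonate, C[Si](C)(C)OS(=O)(=O)C(F)(F)F
Why: Twofold soft enolisation and O-silylation of the β-diketone (silyl enol ether formation) gives the 1,3-bis(silyloxy)diene whose terminal CH2 is its nucleophilic carbon.

Step 3
Reactants: 2 3-methoxy-4-(methoxymethoxy)benzaldehyde; 4 (3Z)-2,4-bis(trimethylsilyloxy)penta-1,3-diene
Product: 6 (2S)-2-[3-methoxy-4-(methoxymethoxy)phenyl]-6-methyl-2,3-dihydro-4H-pyran-4-one, via open-chain aldol adduct 5 (not isolated)
Conditions: Ti(OiPr)4 (10 mol %), (S)-BINOL (10 mol %), 4 Å MS, THF, −78 °C → rt; then TFA (0.2 equiv), CH2Cl2, 0 °C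
Reagents that add atoms: none
Why: The chiral titanium BINOLate activates the aldehyde and the diene terminus adds to its Si face in a vinylogous Mukaiyama aldol reaction, which sets C2 as S under ligand control, after which acid removes the silyl groups and cyclodehydrates the δ-hydroxy β-diketone 5 to the dihydropyranone, the whole amounting to a stepwise hetero-Diels–Alder reaction.

Step 4
Reactants: 6 (2S)-2-[3-methoxy-4-(methoxymethoxy)phenyl]-6-methyl-2,3-dihydro-4H-pyran-4-one
Product: 8 [(2S)-2-(3-methoxy-4-(methoxymethoxy)phenyl)-4-oxo-2,3-dihydro-4H-pyran-6-yl]acetic acid, via lithium dienolate 7 (not isolated)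
Conditions: LiN(SiMe3)2 (1.2 equiv), THF, −78 °C; CO2 (g), −78 → −40 °C; cold 1 M HCl to pH 3
Reagents that add atoms: carbon dioxide, O=C=O
Why: Gamma-deprotonation of the 6-methyl group gives the linearly conjugated dienolate typical of 6-methyl-2,3-dihydropyran-4-ones, and its terminal carbon is carboxylated by CO2, an electrophile without acidic hydrogens that cannot quench the enolate or form a ketene, while the low temperature keeps any C3 enolate from opening ring C by β-elimination (enolate carboxylation).

Step 5
Reactants: 9 dimethyl malonate; 10 prenyl bromide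
Product: 11 dimethyl 2-(3-methylbut-2-enyl)malonate
Conditions: NaH (1.0 equiv), 9 (2.0 equiv), THF, 0 °C; 10, 0 °C → rt
Reagents that add atoms: none
Why: Malonic ester alkylation, an SN2 displacement of the primary allylic bromide by the sodium enolate, with the malonate in excess to hold back dialkylation.

Step 6
Reactants: 11 dimethyl 2-(3-methylbut-2-enyl)malonate
Product: 12 2-(methoxycarbonyl)-5-methylhex-4-enoic acid (racemic)
Conditions: KOH (1.0 equiv), MeOH, 0 °C → rt; then 1 M HCl
Reagents that add atoms: potassium hydroxide, [K+].[OH-]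
Why: Ester saponification stops at the half ester because the carboxylate formed first repels a second hydroxide, so one equivalent of KOH removes one methyl group only.

Step 7
Reactants: 8 [(2S)-2-(3-methoxy-4-(methoxymethoxy)phenyl)-4-oxo-2,3-dihydro-4H-pyran-6-yl]acetic acid; 12 2-(methoxycarbonyl)-5-methylhex-4-enoic acid
Product: 16 methyl 2-(3-methylbut-2-enyl)-3-oxo-4-[(2S)-2-(3-methoxy-4-(methoxymethoxy)phenyl)-4-oxo-2,3-dihydro-4H-pyran-6-yl]butanoate (both epimers at the ester α-carbon), via acyl imidazole 13 (not isolated), via magnesium half-ester salt 14 (not isolated), via acylmalonic half ester 15 (not isolated)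
Conditions: 12 (2.4 equiv), Mg(OEt)2 (1.2 equiv), THF, rt, then evaporation; 8, CDI (1.1 equiv), THF, 0 °C → rt; both combined, THF, rt → 40 °C; cold 0.5 M HCl
Reagents that add atoms: none
Why: Decarboxylative Claisen condensation (Masamune–Brooks reaction): the magnesium-chelated enolate of the malonic half ester is C-acylated by the acyl imidazole under nearly neutral conditions and then loses CO2, so the β-keto ester arises with the prenyl group already on the future C6 and without exposure of the C2 stereocentre to a strong base.

Step 8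
Reactants: 16 methyl 2-(3-methylbut-2-enyl)-3-oxo-4-[(2S)-2-(3-methoxy-4-(methoxymethoxy)phenyl)-4-oxo-2,3-dihydro-4H-pyran-6-yl]butanoate
Product: 19 (2S)-5,7-dihydroxy-2-[3-methoxy-4-(methoxymethoxy)phenyl]-6-(3-methylbut-2-enyl)-2,3-dihydro-4H-chromen-4-one, via magnesium dienolate 17 (not isolated), via cyclised triketone 18 (not isolated)
Conditions: Mg(OMe)2 (4 equiv), MeOH–THF, argon, 0 °C → rt; then cold 1 M HCl to pH 3
Reagents that add atoms: none
Why: Proposed new method: Mg(OMe)2 should remove a proton from the C8 methylene, which lies between the C7 ketone and the β-carbon of the ring C vinylogous ester, to give the magnesium-bound extended dienolate 17 that is nucleophilic at C4a; C4a then adds to the magnesium-activated ester carbonyl C5, methoxide leaves, and triketone 18 enolises at C4a–H and C6–H to the aromatic 5,7-diol. The closest known reaction type is the magnesium alkoxide- or hydroxide-mediated Claisen cyclisation of open-chain 3,5,7-triketo esters to acylphloroglucinols; what is new is that one chain carbonyl is held as the C8a–O1 enol ether, so the nucleophile is the α-carbon of a cyclic vinylogous ester. Ring A closes in a 6-(enolendo)-exo-trig mode, which is geometrically allowed because the C8 chain is cis to C4a–H on the C4a=C8a bond, whereas an aldol closure onto C4 would need a trans double bond in a six-membered ring. No stereocentre is created, and C2 is carried through because the C2–O1 bond is not touched. The selectivity needed is C-acylation at C4a in preference to loss of a C3 proton, which would open ring C by β-elimination and scramble C2; it rests on the far higher acidity of C6–H and C8–H, whose anions take up the base and lower the acidity of C3–H, on magnesium chelation that holds C5 within reach of C4a, and on the lowest workable temperature and time. Aromatisation to the magnesium phenoxide should make the closure irreversible.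

Step 9
Reactants: 19 (2S)-5,7-dihydroxy-2-[3-methoxy-4-(methoxymethoxy)phenyl]-6-(3-methylbut-2-enyl)-2,3-dihydro-4H-chromen-4-one
Product: 20 (2S)-5,7-dihydroxy-2-(4-hydroxy-3-methoxyphenyl)-6-(3-methylbut-2-enyl)-2,3-dihydro-4H-chromen-4-one (CNP0142940.1)
Conditions: HCl (1.25 M in MeOH), MeOH, rt
Reagents that add atoms: none
Why: Acid-catalysed acetal exchange with methanol releases the 4'-phenol as dimethoxymethane leaves, while dilute acid at room temperature neither opens ring C, whose C4 carbonyl is hydrogen-bonded to 5-OH, nor adds the 5- or 7-hydroxyl across the prenyl double bond.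

Compound list

1 | vanillin (4-hydroxy-3-methoxybenzaldehyde) | COc1cc(C=O)ccc1O | starting material
2 | 3-methoxy-4-(methoxymethoxy)benzaldehyde | COCOc1ccc(C=O)cc1OC | intermediate
3 | acetylacetone (pentane-2,4-dione) | CC(=O)CC(C)=O | starting material
4 | (3Z)-2,4-bis(trimethylsilyloxy)penta-1,3-diene | C=C(O[Si](C)(C)C)/C=C(/C)O[Si](C)(C)C | intermediate
5 | (6S)-6-hydroxy-6-[3-methoxy-4-(methoxymethoxy)phenyl]hexane-2,4-dione (open-chain aldol adduct) | COc1cc([C@@H](O)CC(=O)CC(C)=O)ccc1OCOC | intermediate (not isolated)
6 | (2S)-2-[3-methoxy-4-(methoxymethoxy)phenyl]-6-methyl-2,3-dihydro-4H-pyran-4-one | COc1cc([C@@H]2CC(=O)C=C(C)O2)ccc1OCOC | intermediate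
7 | lithium (2S)-2-[3-methoxy-4-(methoxymethoxy)phenyl]-6-methylidene-3,6-dihydro-2H-pyran-4-olate (extended dienolate) | COc1cc([C@@H]2CC([O-])=CC(=C)O2)ccc1OCOC.[Li+] | intermediate (not isolated)
8 | [(2S)-2-(3-methoxy-4-(methoxymethoxy)phenyl)-4-oxo-2,3-dihydro-4H-pyran-6-yl]acetic acid | COc1cc([C@@H]2CC(=O)C=C(CC(=O)O)O2)ccc1OCOC | intermediate
9 | dimethyl malonate | COC(=O)CC(=O)OC | starting material
10 | prenyl bromide (1-bromo-3-methylbut-2-ene) | CC(C)=CCBr | starting material
11 | dimethyl 2-(3-methylbut-2-enyl)malonate | COC(=O)C(CC=C(C)C)C(=O)OC | intermediate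
12 | 2-(methoxycarbonyl)-5-methylhex-4-enoic acid (racemic) | COC(=O)C(CC=C(C)C)C(=O)O | intermediate
13 | 1-{[(2S)-2-(3-methoxy-4-(methoxymethoxy)phenyl)-4-oxo-2,3-dihydro-4H-pyran-6-yl]acetyl}imidazole | COc1cc([C@@H]2CC(=O)C=C(CC(=O)n3ccnc3)O2)ccc1OCOC | intermediate (not isolated)
14 | magnesium bis[2-(methoxycarbonyl)-5-methylhex-4-enoate] | COC(=O)C(CC=C(C)C)C(=O)[O-].COC(=O)C(CC=C(C)C)C(=O)[O-].[Mg+2] | intermediate (not isolated)
15 | 2-(methoxycarbonyl)-2-{[(2S)-2-(3-methoxy-4-(methoxymethoxy)phenyl)-4-oxo-2,3-dihydro-4H-pyran-6-yl]acetyl}-5-methylhex-4-enoic acid (present as its magnesium carboxylate) | COc1cc([C@@H]2CC(=O)C=C(CC(=O)C(CC=C(C)C)(C(=O)O)C(=O)OC)O2)ccc1OCOC | intermediate (not isolated)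
16 | methyl 2-(3-methylbut-2-enyl)-3-oxo-4-[(2S)-2-(3-methoxy-4-(methoxymethoxy)phenyl)-4-oxo-2,3-dihydro-4H-pyran-6-yl]butanoate (both epimers at the ester α-carbon) | COc1cc([C@@H]2CC(=O)C=C(CC(=O)C(CC=C(C)C)C(=O)OC)O2)ccc1OCOC | intermediate (precursor of the key step)
17 | methoxymagnesium dienolate of 16 (C8 deprotonated, charge spread over O4, C4a, C8 and O7) | COc1cc([C@@H]2CC([O-])=CC(=CC(=O)C(CC=C(C)C)C(=O)OC)O2)ccc1OCOC.[Mg+2].C[O-] | intermediate (not isolated)
18 | (2S)-2-[3-methoxy-4-(methoxymethoxy)phenyl]-6-(3-methylbut-2-enyl)-2,3,4a,6-tetrahydrochromene-4,5,7-trione (non-aromatic Claisen product, mixture at C4a and C6) | COc1cc([C@@H]2CC(=O)C3C(=O)C(CC=C(C)C)C(=O)C=C3O2)ccc1OCOC | intermediate (not isolated)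
19 | (2S)-5,7-dihydroxy-2-[3-methoxy-4-(methoxymethoxy)phenyl]-6-(3-methylbut-2-enyl)-2,3-dihydro-4H-chromen-4-one | COc1cc([C@@H]2CC(=O)c3c(cc(O)c(CC=C(C)C)c3O)O2)ccc1OCOC | intermediate (product of the key step)
20 | (2S)-5,7-dihydroxy-2-(4-hydroxy-3-methoxyphenyl)-6-(3-methylbut-2-enyl)-2,3-dihydro-4H-chromen-4-one | COc1cc([C@@H]2CC(=O)c3c(cc(O)c(CC=C(C)C)c3O)O2)ccc1O | target

Total step count: 9. Longest linear sequence: 6 steps from vanillin (steps 1, 3, 4, 7, 8, 9); steps 2, 5 and 6 are side branches.

Steps most likely to fail

1. Step 8 (proposed new method). The β-keto ester may stay parked as its unreactive magnesium enolate so that C4a never reaches C5. Methoxide may cleave the chain by retro-Claisen reaction or add to C8a. A proton may be lost from C3, in 16 or in 19, so that ring C opens by β-elimination and recloses without facial control, which erodes the configuration at C2. The fallback uses known chemistry, sets out from 2 and 10 and comes back at 20; ring A is bought ready-made and ring C is closed last. Commercial 2',4',6'-trihydroxyacetophenone is C-prenylated with 10 (aqueous KOH) to 1-[2,4,6-trihydroxy-3-(3-methylbut-2-enyl)phenyl]ethanone F1, which NaH and MOMCl in DMF convert into its tris-MOM ether F2. Claisen–Schmidt condensation of F2 with 2 (KOH, EtOH) gives the tetra-MOM chalcone F3, and HCl in MeOH removes all four acetals to give the free chalcone F4. F4 cyclises by oxa-Michael addition (NaOAc, EtOH, reflux) to the racemic target F5 together with its 8-prenyl isomer F6. Chromatography removes F6, and preparative HPLC on a chiral stationary phase separates the enantiomers of F5 to give 20. This path gives up regio- and enantiocontrol and pays for both by separation.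

2. Step 4. Deprotonation may occur at C3 instead of the 6-methyl group, leading to carboxylation at C3 or to β-elimination that opens ring C and lowers the enantiomeric purity. The vinylogous β-keto acid may also lose CO2 during isolation. The fallback sets out from 5 and comes back at 8; the carboxyl group is attached to the open chain, where the C2 oxygen is a silyl ether and cannot leave. Compound 5 is isolated by leaving out the TFA treatment in step 3 and removing the silyl groups with dilute aqueous acid. It is protected (TBSCl, imidazole, DMF) as (6S)-6-(tert-butyldimethylsilyloxy)-6-[3-methoxy-4-(methoxymethoxy)phenyl]hexane-2,4-dione F7. The dianion of F7 (LiN(i-Pr)2, 2.2 equiv, THF, −78 → 0 °C) is carboxylated at its terminal methyl carbon with CO2 to give (7S)-7-(tert-butyldimethylsilyloxy)-7-[3-methoxy-4-(methoxymethoxy)phenyl]-3,5-dioxoheptanoic acid F8. Cold F8 is treated at once with aqueous HF in MeCN, which removes the silyl group and cyclodehydrates the δ-hydroxy β-diketone to 8.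

3. Step 3. The electron-rich aldehyde may react slowly and with poor facial selectivity, and the MOM acetal may be partly lost in the acid step. The fallback sets out from 2 and 3 and comes back at 6; the catalytic asymmetric step is replaced by a racemic synthesis and a resolution. The dianion of 3 (NaH, then n-BuLi, THF, 0 °C) adds through its terminal carbon to 2 to give racemic 6-hydroxy-6-[3-methoxy-4-(methoxymethoxy)phenyl]hexane-2,4-dione F9. Catalytic TsOH in CH2Cl2 cyclodehydrates F9 to racemic 2-[3-methoxy-4-(methoxymethoxy)phenyl]-6-methyl-2,3-dihydro-4H-pyran-4-one F10. Preparative HPLC of F10 on a polysaccharide chiral stationary phase gives 6.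

Further compounds

F1 | step 8 | 1-[2,4,6-trihydroxy-3-(3-methylbut-2-enyl)phenyl]ethanone | CC(=O)c1c(O)cc(O)c(CC=C(C)C)c1O
F2 | step 8 | 1-[2,4,6-tris(methoxymethoxy)-3-(3-methylbut-2-enyl)phenyl]ethanone | CC(=O)c1c(OCOC)cc(OCOC)c(CC=C(C)C)c1OCOC
F3 | step 8 | (E)-3-[3-methoxy-4-(methoxymethoxy)phenyl]-1-[2,4,6-tris(methoxymethoxy)-3-(3-methylbut-2-enyl)phenyl]prop-2-en-1-one | COCOc1ccc(/C=C/C(=O)c2c(OCOC)cc(OCOC)c(CC=C(C)C)c2OCOC)cc1OC
F4 | step 8 | (E)-3-(4-hydroxy-3-methoxyphenyl)-1-[2,4,6-trihydroxy-3-(3-methylbut-2-enyl)phenyl]prop-2-en-1-one | COc1cc(/C=C/C(=O)c2c(O)cc(O)c(CC=C(C)C)c2O)ccc1O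
F5 | step 8 | racemic 5,7-dihydroxy-2-(4-hydroxy-3-methoxyphenyl)-6-(3-methylbut-2-enyl)-2,3-dihydro-4H-chromen-4-one | COc1cc(C2CC(=O)c3c(cc(O)c(CC=C(C)C)c3O)O2)ccc1O
F6 | step 8 | racemic 5,7-dihydroxy-2-(4-hydroxy-3-methoxyphenyl)-8-(3-methylbut-2-enyl)-2,3-dihydro-4H-chromen-4-one | COc1cc(C2CC(=O)c3c(O)cc(O)c(CC=C(C)C)c3O2)ccc1O
F7 | step 4 | (6S)-6-(tert-butyldimethylsilyloxy)-6-[3-methoxy-4-(methoxymethoxy)phenyl]hexane-2,4-dione | COc1cc([C@@H](O[Si](C)(C)C(C)(C)C)CC(=O)CC(C)=O)ccc1OCOC
F8 | step 4 | (7S)-7-(tert-butyldimethylsilyloxy)-7-[3-methoxy-4-(methoxymethoxy)phenyl]-3,5-dioxoheptanoic acid | COc1cc([C@@H](O[Si](C)(C)C(C)(C)C)CC(=O)CC(=O)CC(=O)O)ccc1OCOC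
F9 | step 3 | racemic 6-hydroxy-6-[3-methoxy-4-(methoxymethoxy)phenyl]hexane-2,4-dione | COc1cc(C(O)CC(=O)CC(C)=O)ccc1OCOC
F10 | step 3 | racemic 2-[3-methoxy-4-(methoxymethoxy)phenyl]-6-methyl-2,3-dihydro-4H-pyran-4-one | COc1cc(C2CC(=O)C=C(C)O2)ccc1OCOC
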